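The readings were computed for substances that don't exist.

- Slowness is the first thing you see: the teal flask needs 10.0 h to bring E to 80% of the J charged. So keep a ledger on J, the limiting reagent, and ask where each mole stands at the asked time.

| flask | J | Q | temperature | remark | time |
|---|---|---|---|---|---|
| teal | 0.025 M | 31 mM (held) | −20 °C | run made earlier |  |
| blue | 0.038 M | 31 mM (held) | 0 °C | run made earlier |  |
| north-east | 0.050 M | 31 mM (held) |  | at −15 °C until 80 min, from then on at 15 °C | 4.0 h |
| north-west | 0.050 M | 31 mM (held) | 0 °C |  | 4.0 h |
| south | 0.050 M | 31 mM (held) | 15 °C |  | 4.0 h |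
| east | 0.050 M | 31 mM (held) | −15 °C |  | 4.0 h |

| run | time / h | E / % | G / % |
|---|---|---|---|
| teal | 0.833 | 4 | 1 |
| teal | 2.00 | 19 | 0 |
| teal | 2.50 | 29 | 2 |
| teal | 5.00 | 61 | 0 |
| teal | 10.0 | 80 | 3 |
| blue | 0.333 | 2 | 0 |
| blue | 0.667 | 9 | 6 |
| blue | 1.00 | 11 | 0 |
| blue | 2.00 | 23 | 2 |
| blue | 4.00 | 32 | 10 |

(standard deviation of a reading: 2 percentage points)

* the flask with the highest share of E in all that became E or G ("all alike" if they lie within 1.5 percentage points) (north-east / north-west / south / east / all alike)
* share of E in all that became E or G, north-east
* share of E in all that became E or G, north-west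
* share of E in all that became E or G, south
* share of E in all that became E or G, east

- the analysis behind the earlier runs scatters by 2 percentage points, standard deviation
- at the start none of Q is in solution

- Entries: each mole of J is still J, or is E, or is G. In the blue flask at 4.00 h the books read E 32%, G 10%, and by difference J 58.0%.
- My assumption: G comes from E with a first-order constant k. If E grows about evenly, [G]/[E] = k·t/2, which gives 0.156 /h from blue and 0.007500 /h from teal.
- In logarithms the two readings lie 1.32 powers of ten apart. Teal's G is close to the scatter of 2 percentage points, so this is loose.
- Carry the loss number x, the time spent divided by E's time constant: the sum of k·t over the flask's stages. With an even feed of E and one constant k throughout, the share of E (the selectivity) is (1 − e^−x)/x.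
- Stepping along the logarithmic line, east has k = 0.0160 /h, so x = 0.0641 and the share is 96.9%.
- North-west has x = 0.625 and a share of 74.4%.
- South has k = 1.52 /h, so x = 6.09 and a share of 16.4%.
- North-east has x = 4.08, but its k changes at 80 min, so that formula does not hold there and the order of the stages counts. I follow E through both stages: the warm stage shrinks what the cold stage made and adds its own even feed, which gives a share of 16.7%. My pick is east.
- The forecast also names east, with 58% north-east, 80% north-west, 50% south and 95% east, holding that “The G pathway is therefore strongly temperature-sensitive”. My south figure is lower than its figure, and so is my north-east figure.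
- The flasks give 38.2% north-east, 81.0% north-west, 33.9% south and 97.7% east, so east is highest. South lands under the forecast and over my figure.

    Q ⇌ Z, rate k1*(csat - [Z]) (kL = 0.00490 /min)
    E → G (k = 0.00154 /min, Ea = 79.0 kJ/mol)
    J + Z ⇌ E + X (K = 0.573, k = 1.49 /M/min, Ea = 42.0 kJ/mol, ΔH = −64.0 kJ/mol)
    (constants at 0 °C)

- Here Z is dissolved Q and X a by-product. East's books close at J 59.1%, E 39.9% and G 0.958%, beside my share of 96.9%. The relaxation half-life of J + Z and E + X in east, by that step alone, is 0.432 h, shorter than the 4.0 h run, while the loss number stands at 0.0641.
- Now charge east's neighbour with 0.013 M of J: x holds no amount of J, so it stays 0.0641 and the share stays 96.9%. That flask gives 97.7%, with E at 63.5%.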